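**Plan**

1. Retrosynthetic cuts, last-made bond first: O–SiEt3; the oxirane CH–CMe2 and O–CMe2 bonds (aldehyde + isopropylide); the vinyl C=C (to CHO) and the CH2–vinyl bond; the acetyl C–CH3 bond; the side-chain epoxide and allylic C–O bonds; ring C–Cl and C–Br.
2. Forward: the cyclohexane comes intact from (S)-limonene and is halogenated first. The chain is then grown outward from the isopropenyl carbon (CH2OH, epoxide, CH3, vinyl), and the oxirane is the only ring closed, in the last skeletal step.
3. Enabling feature: the oxirane is a CH carbon next to CH2 (a former aldehyde carbon) joined to a CMe2 carbon (an isopropylidene unit). It is the acid-labile ring, so it is made after every halogenation, Lewis-acid and oxidation step; the only competing carbonyl is a methyl ketone on a fully substituted C–OSi carbon.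
4. Stereochemistry: the ring CH comes from (S)-limonene. CHBr and C(Me)Cl come from stereospecific inversions (diaxial HBr opening of the cis-epoxide, then a bromonium shift that inverts both carbons), giving the trans-diequatorial array that direct BrCl addition would not give. The quaternary carbinol comes from Sharpless epoxidation with L-(+)-tartrate, and the oxirane CH from the sulfur stereocentre of the ylide.

Key step: step 14

Assumption: the sense of induction of the oxosulfonium ylide is not known; the salt enantiomer that furnishes the drawn configuration is the one used (both sulfoximine enantiomers are equally available).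

**Route**

Step 1
Reactants: 1 (S)-(−)-limonene
Product: 2 cis-limonene 1,2-oxide [(1S,4S,6R)-1-methyl-4-(prop-1-en-2-yl)-7-oxabicyclo[4.1.0]heptane]
Conditions: mCPBA, CH2Cl2, 0 °C; crude epoxide mixture then pyrrolidine, H2O, 95 °C; distillation of the unreacted cis-epoxide
Reagents that add atoms: 3-chloroperbenzoic acid, OOC(=O)c1cccc(Cl)c1
Why: Prilezhaev epoxidation takes the electron-rich trisubstituted ring alkene without face preference, and the unwanted trans-epoxide (oxygen syn to isopropenyl) is then removed by its much faster Fürst–Plattner aminolysis at the secondary carbon (kinetic separation), so that at most half of the material, the epoxide with oxygen anti to the isopropenyl group, is carried on.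

Step 2
Reactants: 2 cis-limonene 1,2-oxide
Product: 3 (1R,2R,5S)-2-bromo-2-methyl-5-(prop-1-en-2-yl)cyclohexan-1-ol
Conditions: 48% aq. HBr (1.1 equiv), Et2O, −15 °C, short contact; used crude
Reagents that add atoms: hydrogen bromide, Br
Why: Acid-mediated epoxide opening to a bromohydrin in which bromide attacks the tertiary carbon with inversion, the Markovnikov and trans-diaxial (Fürst–Plattner) preferences coinciding for this epoxide, so that Br ends on the face of the isopropenyl group and the secondary OH anti to it, while cold aqueous HBr should not add to the 1,1-disubstituted alkene in that time.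

Step 3
Reactants: 3 (1R,2R,5S)-2-bromo-2-methyl-5-(prop-1-en-2-yl)cyclohexan-1-ol
Product: 4 (1S,2S,4S)-2-bromo-1-chloro-1-methyl-4-(prop-1-en-2-yl)cyclohexane
Conditions: 1-chloro-N,N,2-trimethylprop-1-en-1-amine (1.2 equiv), CH2Cl2, 0 °C → rt
Reagents that add atoms: 1-chloro-N,N,2-trimethylprop-1-en-1-amine, CC(C)=C(Cl)N(C)C
Why: Deoxychlorination with neighbouring-group participation: the O-alkyl imidate leaves with help from the antiperiplanar axial tertiary bromide, and the chloride of the ion pair opens the bromonium ion at its tertiary carbon from the opposite face (Markovnikov), so that bromine has shifted to the secondary carbon, both carbons are inverted, and the trans-diequatorial bromochloride results under neutral conditions.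

Step 4
Reactants: 4 (1S,2S,4S)-2-bromo-1-chloro-1-methyl-4-(prop-1-en-2-yl)cyclohexane
Product: 5 2-[(1S,3S,4S)-3-bromo-4-chloro-4-methylcyclohexyl]prop-2-en-1-ol
Conditions: SeO2 (20 mol %), t-BuOOH, salicylic acid (10 mol %), CH2Cl2, rt
Reagents that add atoms: tert-butyl hydroperoxide, CC(C)(C)OO
Why: Selenium dioxide allylic oxidation (ene reaction, then [2,3]-sigmatropic shift) of a 1,1-disubstituted alkene, which is expected to take the allylic methyl group in preference to the ring methine.

Step 5
Reactants: 5 2-[(1S,3S,4S)-3-bromo-4-chloro-4-methylcyclohexyl]prop-2-en-1-ol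
Product: 6 [(2S)-2-[(1S,3S,4S)-3-bromo-4-chloro-4-methylcyclohexyl]oxiran-2-yl]methanol
Conditions: Ti(OiPr)4 (10 mol %), L-(+)-diethyl tartrate (12 mol %), t-BuOOH, 4 Å MS, CH2Cl2, −20 °C
Reagents that add atoms: tert-butyl hydroperoxide, CC(C)(C)OO
Why: Sharpless asymmetric epoxidation, in which the L-(+)-tartrate catalyst delivers oxygen to the alkene face that gives the (S)-configured 2,2-disubstituted epoxy alcohol, so the later quaternary carbinol centre is set by the reagent and not by the remote ring centres.

Step 6
Reactants: 6 [(2S)-2-[(1S,3S,4S)-3-bromo-4-chloro-4-methylcyclohexyl]oxiran-2-yl]methanol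
Product: 7 (2R)-2-[(1S,3S,4S)-3-bromo-4-chloro-4-methylcyclohexyl]oxirane-2-carbaldehyde
Conditions: IBX (2-iodoxybenzoic acid), DMSO, rt
Reagents that add atoms: none
Why: Hypervalent-iodine (IBX) oxidation of the primary alcohol under neutral conditions gives the epoxy aldehyde, which cannot epimerise because its α-carbon is fully substituted (the descriptor changes by priority only).

Step 7
Reactants: 7 (2R)-2-[(1S,3S,4S)-3-bromo-4-chloro-4-methylcyclohexyl]oxirane-2-carbaldehyde
Product: 8 (1RS)-1-[(2R)-2-[(1S,3S,4S)-3-bromo-4-chloro-4-methylcyclohexyl]oxiran-2-yl]ethan-1-ol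
Conditions: MeMgBr, THF, −78 °C
Reagents that add atoms: methylmagnesium bromide, C[Mg]Br
Why: Grignard 1,2-addition to the aldehyde at low temperature is much faster than attack on the epoxide or the alkyl halides; the new carbinol centre is left uncontrolled because it is removed by oxidation in step 9.

Step 8
Reactants: 8 (1RS)-1-[(2R)-2-[(1S,3S,4S)-3-bromo-4-chloro-4-methylcyclohexyl]oxiran-2-yl]ethan-1-ol; 9 vinylmagnesium bromide (3 equiv)
Product: 10 (2RS,3S)-3-[(1S,3S,4S)-3-bromo-4-chloro-4-methylcyclohexyl]hex-5-ene-2,3-diol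
Conditions: CuBr·SMe2 (15 mol %), THF, −40 → −10 °C
Reagents that add atoms: none
Why: Copper-catalysed SN2 opening of a 2,2-disubstituted epoxide by a vinyl Grignard reagent at its only accessible carbon (CH2), which leaves the quaternary C–O centre untouched and turns the epoxide oxygen into the tertiary alcohol; the equatorial halides have no antiperiplanar partner for elimination.

Step 9
Reactants: 10 (2RS,3S)-3-[(1S,3S,4S)-3-bromo-4-chloro-4-methylcyclohexyl]hex-5-ene-2,3-diol
Product: 11 (3S)-3-[(1S,3S,4S)-3-bromo-4-chloro-4-methylcyclohexyl]-3-hydroxyhex-5-en-2-one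
Conditions: IBX (2-iodoxybenzoic acid), DMSO, rt
Reagents that add atoms: none
Why: IBX oxidation of the secondary alcohol of a 1,2-diol to the α-hydroxy ketone, a reagent that does not cleave the glycol C–C bond and cannot oxidise the tertiary alcohol; both carbinol epimers converge on one ketone.

Step 10
Reactants: 11 (3S)-3-[(1S,3S,4S)-3-bromo-4-chloro-4-methylcyclohexyl]-3-hydroxyhex-5-en-2-one
Product: 12 (3S)-3-[(1S,3S,4S)-3-bromo-4-chloro-4-methylcyclohexyl]-3-[(triethylsilyl)oxy]hex-5-en-2-one
Conditions: Et3SiOTf, 2,6-lutidine, CH2Cl2, −78 → −40 °C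
Reagents that add atoms: triethylsilyl trifluoromethanesulfonate, CC[Si](CC)(CC)OS(=O)(=O)C(F)(F)F
Why: Silylation of a hindered tertiary alcohol with a silyl triflate and 2,6-lutidine at low temperature, conditions under which the methyl ketone should not be converted into its silyl enol ether.

Step 11
Reactants: 12 (3S)-3-[(1S,3S,4S)-3-bromo-4-chloro-4-methylcyclohexyl]-3-[(triethylsilyl)oxy]hex-5-en-2-one
Product: 14 (3S)-3-[(1S,3S,4S)-3-bromo-4-chloro-4-methylcyclohexyl]-4-oxo-3-[(triethylsilyl)oxy]pentanal, via ozonide 13 (not isolated)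
Conditions: O3, CH2Cl2, −78 °C; then PPh3, −78 °C → rt
Reagents that add atoms: ozone, [O-][O+]=O
Why: Ozonolysis with reductive work-up cleaves the only remaining C=C bond to the aldehyde, and the silyl ether on the β-oxygen blocks retro-aldol cleavage of the product.

Step 12
Reactants: 15 N,S-dimethyl-S-phenylsulfoximine
Product: 19 N-methyl-S-phenyl-S-(propan-2-yl)sulfoximine, via lithiated S-methyl sulfoximine 16 (not isolated), via S-ethyl sulfoximine 17 (not isolated), via lithiated S-ethyl sulfoximine 18 (not isolated)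
Conditions: n-BuLi, THF, −78 °C; MeI, −78 → 0 °C; then n-BuLi, −78 °C; MeI, −78 °C → rt
Reagents that add atoms: iodomethane, CI
Why: Two successive α-lithiation and C-methylation cycles of the sulfoximine-stabilised carbanion build the isopropyl group without touching the sulfur stereocentre.

Step 13
Reactants: 19 N-methyl-S-phenyl-S-(propan-2-yl)sulfoximine
Product: 20 (dimethylamino)isopropylphenyloxosulfonium tetrafluoroborate
Conditions: Me3OBF4, CH2Cl2, rt
Reagents that add atoms: trimethyloxonium tetrafluoroborate, C[O+](C)C.F[B-](F)(F)F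
Why: N-Alkylation of the basic sulfoximine nitrogen by the oxonium salt gives the aminosulfoxonium salt with retention at sulfur.

Step 14
Reactants: 14 (3S)-3-[(1S,3S,4S)-3-bromo-4-chloro-4-methylcyclohexyl]-4-oxo-3-[(triethylsilyl)oxy]pentanal; 20 (dimethylamino)isopropylphenyloxosulfonium tetrafluoroborate (enantiomer giving the (R)-oxirane)
Product: 22 (3S)-3-[(1S,3S,4S)-3-bromo-4-chloro-4-methylcyclohexyl]-4-[(2R)-3,3-dimethyloxiran-2-yl]-3-[(triethylsilyl)oxy]butan-2-one, via isopropylide 21 (not isolated)
Conditions: 20, NaH, THF–DMSO, 0 °C → rt; then 14, −30 °C → rt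
Reagents that add atoms: none
Why: Proposed new method: the ylide carbon adds to the aldehyde C=O to give a betaine whose alkoxide displaces N,N-dimethylbenzenesulfinamide from the CMe2 carbon, so the CH–CMe2 and O–CMe2 bonds form and the oxirane closes by 3-exo-tet ring closure. The closest known reactions are isopropylidene transfer to aldehydes and ketones from racemic (dimethylamino)aryloxosulfonium isopropylides and from diphenylsulfonium isopropylide (Johnson–Corey–Chaykovsky epoxidation), and enantioselective methylene or benzylidene transfer from non-racemic sulfur ylides; an enantiopure isopropylide acting on a chiral aldehyde is not known. The salt has a single acidic C–H, because the S-phenyl and NMe2 groups offer none at the atoms bound to sulfur, so the ylide forms regiospecifically, and its sulfur stereocentre is configurationally stable. The new (R)-configured oxirane CH requires attack on the Si face of the aldehyde and is meant to be set by the sulfur stereocentre, whose O, NMe2 and phenyl groups make the two gauche placements of the carbonyl oxygen in the addition and closure transition states unequal, possibly helped by the β-silyloxy quaternary centre. The step needs chemoselectivity for the aldehyde over the methyl ketone, secured by the fully substituted carbon that shields the ketone, and it needs the β-oxygen to stay in place, secured by the silyl ether (no retro-aldol) and by the lower basicity of an oxosulfonium ylide, which limits enolisation and β-elimination.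

Step 15
Reactants: 22 (3S)-3-[(1S,3S,4S)-3-bromo-4-chloro-4-methylcyclohexyl]-4-[(2R)-3,3-dimethyloxiran-2-yl]-3-[(triethylsilyl)oxy]butan-2-one
Product: 23 (3S)-3-[(1S,3S,4S)-3-bromo-4-chloro-4-methylcyclohexyl]-4-[(2R)-3,3-dimethyloxiran-2-yl]-3-hydroxybutan-2-one
Conditions: Bu4NF, AcOH (1:1), THF, 0 °C → rt
Reagents that add atoms: none
Why: Fluoride-mediated desilylation buffered with acetic acid should free the tertiary alcohol without acid-catalysed attack of that hydroxyl on the trisubstituted oxirane and without base-induced loss of the halides.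

**Compound list**

1 | (S)-(−)-limonene | CC(=C)[C@H]1CCC(C)=CC1 | starting material
2 | cis-limonene 1,2-oxide, (1S,4S,6R)-1-methyl-4-(prop-1-en-2-yl)-7-oxabicyclo[4.1.0]heptane | CC(=C)[C@H]1CC[C@]2(C)O[C@@H]2C1 | intermediate
3 | (1R,2R,5S)-2-bromo-2-methyl-5-(prop-1-en-2-yl)cyclohexan-1-ol | CC(=C)[C@H]1CC[C@@](C)(Br)[C@H](O)C1 | intermediate
4 | (1S,2S,4S)-2-bromo-1-chloro-1-methyl-4-(prop-1-en-2-yl)cyclohexane | CC(=C)[C@H]1CC[C@](C)(Cl)[C@@H](Br)C1 | intermediate
5 | 2-[(1S,3S,4S)-3-bromo-4-chloro-4-methylcyclohexyl]prop-2-en-1-ol | OCC(=C)[C@H]1CC[C@](C)(Cl)[C@@H](Br)C1 | intermediate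
6 | [(2S)-2-[(1S,3S,4S)-3-bromo-4-chloro-4-methylcyclohexyl]oxiran-2-yl]methanol | OC[C@]1(CO1)[C@H]2CC[C@](C)(Cl)[C@@H](Br)C2 | intermediate
7 | (2R)-2-[(1S,3S,4S)-3-bromo-4-chloro-4-methylcyclohexyl]oxirane-2-carbaldehyde | O=C[C@]1(CO1)[C@H]2CC[C@](C)(Cl)[C@@H](Br)C2 | intermediate
8 | (1RS)-1-[(2R)-2-[(1S,3S,4S)-3-bromo-4-chloro-4-methylcyclohexyl]oxiran-2-yl]ethan-1-ol (both carbinol epimers) | CC(O)[C@]1(CO1)[C@H]2CC[C@](C)(Cl)[C@@H](Br)C2 | intermediate
9 | vinylmagnesium bromide | C=C[Mg]Br | starting material
10 | (2RS,3S)-3-[(1S,3S,4S)-3-bromo-4-chloro-4-methylcyclohexyl]hex-5-ene-2,3-diol (both C2 epimers) | CC(O)[C@](O)(CC=C)[C@H]1CC[C@](C)(Cl)[C@@H](Br)C1 | intermediate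
11 | (3S)-3-[(1S,3S,4S)-3-bromo-4-chloro-4-methylcyclohexyl]-3-hydroxyhex-5-en-2-one | CC(=O)[C@](O)(CC=C)[C@H]1CC[C@](C)(Cl)[C@@H](Br)C1 | intermediate
12 | (3S)-3-[(1S,3S,4S)-3-bromo-4-chloro-4-methylcyclohexyl]-3-[(triethylsilyl)oxy]hex-5-en-2-one | CC(=O)[C@](O[Si](CC)(CC)CC)(CC=C)[C@H]1CC[C@](C)(Cl)[C@@H](Br)C1 | intermediate
13 | ozonide, (3S)-3-[(1S,3S,4S)-3-bromo-4-chloro-4-methylcyclohexyl]-4-(1,2,4-trioxolan-3-yl)-3-[(triethylsilyl)oxy]butan-2-one (both trioxolane epimers) | CC(=O)[C@](O[Si](CC)(CC)CC)(CC1OCOO1)[C@H]2CC[C@](C)(Cl)[C@@H](Br)C2 | intermediate (not isolated)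
14 | (3S)-3-[(1S,3S,4S)-3-bromo-4-chloro-4-methylcyclohexyl]-4-oxo-3-[(triethylsilyl)oxy]pentanal | CC(=O)[C@](O[Si](CC)(CC)CC)(CC=O)[C@H]1CC[C@](C)(Cl)[C@@H](Br)C1 | intermediate
15 | N,S-dimethyl-S-phenylsulfoximine (one enantiomer; sulfur stereochemistry not shown in 15–21) | CS(=O)(=NC)c1ccccc1 | starting material
16 | lithiated S-methyl sulfoximine, S-(lithiomethyl)-N-methyl-S-phenylsulfoximine | [Li]CS(=O)(=NC)c1ccccc1 | intermediate (not isolated)
17 | S-ethyl-N-methyl-S-phenylsulfoximine | CCS(=O)(=NC)c1ccccc1 | intermediate (not isolated)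
18 | lithiated S-ethyl sulfoximine, S-(1-lithioethyl)-N-methyl-S-phenylsulfoximine | CC([Li])S(=O)(=NC)c1ccccc1 | intermediate (not isolated)
19 | N-methyl-S-phenyl-S-(propan-2-yl)sulfoximine | CC(C)S(=O)(=NC)c1ccccc1 | intermediate
20 | (dimethylamino)isopropylphenyloxosulfonium tetrafluoroborate | CC(C)[S+](=O)(N(C)C)c1ccccc1.F[B-](F)(F)F | intermediate
21 | (dimethylamino)phenyloxosulfonium isopropylide | C[C-](C)[S+](=O)(N(C)C)c1ccccc1 | intermediate (not isolated)
22 | (3S)-3-[(1S,3S,4S)-3-bromo-4-chloro-4-methylcyclohexyl]-4-[(2R)-3,3-dimethyloxiran-2-yl]-3-[(triethylsilyl)oxy]butan-2-one | CC(=O)[C@](O[Si](CC)(CC)CC)(C[C@H]1OC1(C)C)[C@H]2CC[C@](C)(Cl)[C@@H](Br)C2 | intermediate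
23 | (3S)-3-[(1S,3S,4S)-3-bromo-4-chloro-4-methylcyclohexyl]-4-[(2R)-3,3-dimethyloxiran-2-yl]-3-hydroxybutan-2-one | CC(=O)[C@](O)(C[C@H]1OC1(C)C)[C@H]1CC[C@](C)(Cl)[C@@H](Br)C1 | target

**Step count**

Total: 15 steps (13 in the main line, 2 for the ylide precursor). Longest linear sequence: 13 steps (steps 1–11, 14, 15) from (S)-limonene.

**Steps most likely to fail**

Step 14. The sulfur stereocentre may discriminate poorly between the two aldehyde faces, and the basic ylide may enolise the aldehyde so that triethylsilanolate is lost by β-elimination. The fallback uses known chemistry, sets out from 14 and comes back at 22. Wittig olefination of 14 with isopropylidenetriphenylphosphorane (i-PrPPh3I, KN(SiMe3)2, THF, −78 °C) should give the trisubstituted alkene (3S)-3-[(1S,3S,4S)-3-bromo-4-chloro-4-methylcyclohexyl]-6-methyl-3-[(triethylsilyl)oxy]hept-5-en-2-one F1. Shi epoxidation of that alkene (1,2:4,5-di-O-isopropylidene-β-D-erythro-2,3-hexodiulo-2,6-pyranose as catalyst, KHSO5, K2CO3, MeCN–dimethoxymethane–H2O, 0 °C) is expected, through its spiro transition state, to deliver oxygen to the face that gives the (R)-oxirane.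

Step 3. After ionisation the bromonium ion may pass Br+ to the isopropenyl double bond of a second molecule, or lose a proton, faster than it collapses with chloride; either would scramble the C–Br/C–Cl array. The fallback masks the alkene as a ketone, sets out from 2 and comes back at 4. Ozonolysis of the isopropenyl group of 2 (O3, CH2Cl2, −78 °C; PPh3) should give the keto epoxide 1-[(1R,3S,6S)-6-methyl-7-oxabicyclo[4.1.0]heptan-3-yl]ethan-1-one F2. Opening with cold aqueous HBr as in step 2 gives the bromohydrin 1-[(1S,3R,4R)-4-bromo-3-hydroxy-4-methylcyclohexyl]ethan-1-one F3. The α-chloroenamine of step 3 then gives the bromochloro ketone 1-[(1S,3S,4S)-3-bromo-4-chloro-4-methylcyclohexyl]ethan-1-one F4, and Petasis methylenation with Cp2TiMe2 (toluene, 65 °C), a non-basic reagent that should leave the stereocentre next to the carbonyl untouched, returns to 4.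

Step 4. The ene reaction may also take the ring methine C–H next to the alkene, and the allylic alcohol may be oxidised on to the enal. The fallback replaces the selenium oxidation by chlorination and substitution, sets out from 4 and comes back at 5. Ene-type chlorination with HOCl generated from Ca(OCl)2 and CO2 (CH2Cl2–H2O, 0 °C) should give the allylic chloride (1S,2S,4S)-2-bromo-1-chloro-4-(3-chloroprop-1-en-2-yl)-1-methylcyclohexane F5. Displacement with KOAc (DMF, 50 °C) gives 2-[(1S,3S,4S)-3-bromo-4-chloro-4-methylcyclohexyl]prop-2-en-1-yl acetate F6, and methanolysis (K2CO3, MeOH, 0 °C) gives 5.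

**Further compounds**

F1 | step 14 | (3S)-3-[(1S,3S,4S)-3-bromo-4-chloro-4-methylcyclohexyl]-6-methyl-3-[(triethylsilyl)oxy]hept-5-en-2-one | CC(=O)[C@](O[Si](CC)(CC)CC)(CC=C(C)C)[C@H]1CC[C@](C)(Cl)[C@@H](Br)C1
F2 | step 3 | 1-[(1R,3S,6S)-6-methyl-7-oxabicyclo[4.1.0]heptan-3-yl]ethan-1-one | CC(=O)[C@H]1CC[C@]2(C)O[C@@H]2C1
F3 | step 3 | 1-[(1S,3R,4R)-4-bromo-3-hydroxy-4-methylcyclohexyl]ethan-1-one | CC(=O)[C@H]1CC[C@@](C)(Br)[C@H](O)C1
F4 | step 3 | 1-[(1S,3S,4S)-3-bromo-4-chloro-4-methylcyclohexyl]ethan-1-one | CC(=O)[C@H]1CC[C@](C)(Cl)[C@@H](Br)C1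
F5 | step 4 | (1S,2S,4S)-2-bromo-1-chloro-4-(3-chloroprop-1-en-2-yl)-1-methylcyclohexane | ClCC(=C)[C@H]1CC[C@](C)(Cl)[C@@H](Br)C1
F6 | step 4 | 2-[(1S,3S,4S)-3-bromo-4-chloro-4-methylcyclohexyl]prop-2-en-1-yl acetate | CC(=O)OCC(=C)[C@H]1CC[C@](C)(Cl)[C@@H](Br)C1
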